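A small charge of E, 0.75 M in the ochre run, and a larger one, 3 M in the blue run, are what we have, and the new flask lies between them.

| setting | ochre | blue | flask |
|---|---|---|---|
| E | 0.75 M | 3 M | 1.5 M |
| remark | run made earlier | run made earlier |  |
| time |  |  | 25 min |

| run | time / min | Z / % | X / % | E / % |
|---|---|---|---|---|
| ochre | 1.50 | 19.6 | 2.6 | 15.9 |
| ochre | 5.00 | 49.9 | 26.7 | 1.1 |
| ochre | 8.00 | 59.5 | 44.5 | 0 |
| ochre | 12.0 | 65.7 | 55.6 | 0 |
| ochre | 20.0 | 69.6 | 62.8 | 1.8 |
| ochre | 25.0 | 72.2 | 66.6 | 0.3 |
| ochre | 30.0 | 73.8 | 66.2 | 0.4 |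
| blue | 4.00 | 44.0 | 23.2 | 1.4 |
| blue | 8.00 | 60.8 | 48.2 | 0 |
| blue | 12.0 | 66.8 | 61.5 | 0.4 |
| blue | 15.0 | 69.7 | 67.0 | 0 |
| blue | 20.0 | 72.6 | 71.1 | 1.5 |
| blue | 25.0 | 77.9 | 72.9 | 0.5 |
| blue | 30.0 | 78.3 | 76.8 | 0 |

(standard deviation of a reading: 1 percentage point)

* the Z and X together standing at 25 min, as a percentage of the E charged
* concentration of Z in solution at 25 min, in percent of saturation

- for Z the X are counted in
- as a solid, counted per litre of solution: X

*What is Z minus X?* Z counts the crystals in, so Z minus X is the dissolved Z in percent of the charge. Multiplied by the charge, it becomes a concentration.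

*Where does it stand late?* Averaged over the last 3 readings, ochre gives 0.0500 M and blue 0.0800 M.

*So is that the solubility?* A solubility would be one number at one temperature, yet blue reads higher than ochre. So I work in logarithms to base ten and define the charge exponent n, the decades late dissolved Z rises per decade of charge, read over these same late times. From the two runs, n reads 0.339.

*And this flask?* Its charge lies 0.301 decades above ochre's, so I estimate its dissolved Z 0.102 decades higher, at 0.0632 M.

*In percent of what?* Ochre's X reads higher late on, from 62.8 % to 66.2 %, so I take ochre's solution to stand at or above saturation, and I read 0.0500 M as an estimated ceiling on the solubility, within its scatter. My estimate for the flask is then about 126 % of saturation or somewhat more, a supersaturated solution.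

*How firm is blue's figure?* It is a mean of small differences between large readings, uncertain by 0.0245 M, so n is a rough reading.

The forecast gives 74 % and 108 %, reasoning that “Slow continuing Z formation keeps a slight excess”. Its saturation figure lies below my 126 %.

The flask gives 74.9 % and 135 %, which is 27 percentage points above the forecast's saturation figure.

    X ⇌ Z, rate k1*(cs1 - [Z]) while solid is left; crystals form when [Z] > cs1 (solubility = 47.0 mM, k = 0.00699 s⁻¹)
    J ⇌ G (K = 2.90, k = 0.00157 s⁻¹)
    E → J (k = 0.0214 s⁻¹)
    J ⇌ Z (K = 1.73, k = 0.00476 s⁻¹)

At 25 min the flask holds Z 74.9 % and X 70.7 %, so 0.0634 M of Z is dissolved, against the 0.0632 M reckoned. The neighbouring flask takes 0.60 M of E for the same time. It lies 0.0969 decades below ochre, so the exponent puts its dissolved Z at 0.0464 M. That flask stands at Z 70.2 % and X 61.6 %, which is 0.0516 M dissolved.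

The runs come from a simulation with made-up constants.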